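## Retrosynthetic overview

1. Feature (ring A guaiacyl, rings B and C syringyl in chain order, ring D the benzo ring): C2 of the dihydrofuran is the benzylic carbon of ring C, para to the ring C ether oxygen, and its other heteroatom O1 is the phenol oxygen of ring D. Cutting O1–C2 gives a ring C para-quinone methide with the ring D phenol held next to it through C3.
2. The open-chain precursor 16 has one stereocentre (the future C3). It is cut at its CH–CH2 bond to the ring D arylacetyl imide and the ring C benzyl bromide (Evans alkylation).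
3. The two erythro arylglycerol aryl ether units are cut at C7'–C8' and C7–C8 to an aryloxyacetyl imide and an aldehyde (syn aldol, then inversion at the carbinol carbon). Ring B enters as an aldehyde that already carries the next oxyacetyl imide, ring A as silylated vanillin.
4. The enal is cut at the C5–alkene bond of ring D back to the aryl bromide, which also blocks ring D during the oxidation.
5. Ring order: rings A–D come from the starting materials; the dihydrofuran ring (step 12) is the only ring formed.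

Key step: step 12

Remark: the target SMILES is read as (7R,8S) and (7'R,8'S) for the two erythro units (C7–C9 on ring A, C7'–C9' on ring B) and (2R,3S), trans, for the dihydrobenzofuran.

## Route

Step 1
Reactants: 1 5-bromo-2-hydroxy-3-methoxybenzaldehyde
Product: 2 2-(benzyloxy)-5-bromo-3-methoxybenzaldehyde
Conditions: BnBr, K2CO3, DMF, rt
Reagents that add atoms: benzyl bromide, BrCc1ccccc1
Why: Williamson ether synthesis on the acidic ortho-formyl phenol should mask the ring D phenol as a benzyl ether that tolerates the base and hydride steps ahead.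

Step 2
Reactants: 2 2-(benzyloxy)-5-bromo-3-methoxybenzaldehyde
Product: 4 [2-(benzyloxy)-5-bromo-3-methoxyphenyl]acetonitrile, via N-(1-tosyl-2-arylvinyl)formamide 3 (not isolated)
Conditions: TosMIC, KOtBu, DME, −35 °C; then MeOH, reflux
Reagents that add atoms: tosylmethyl isocyanide (TosMIC), Cc1ccc(cc1)S(=O)(=O)C[N+]#[C-]
Why: Van Leusen reductive cyanation, in which the TosMIC anion adds to the aldehyde, the oxazoline opens to formamide 3, and methanolysis with loss of sulfinate leaves the one-carbon homologated nitrile.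

Step 3
Reactants: 4 [2-(benzyloxy)-5-bromo-3-methoxyphenyl]acetonitrile
Product: 5 [2-(benzyloxy)-5-bromo-3-methoxyphenyl]acetic acid
Conditions: KOH, EtOH/H2O, reflux; then aq HCl
Reagents that add atoms: potassium hydroxide, [K+].[OH-]; water, O
Why: alkaline nitrile hydrolysis should give the arylacetic acid, the unactivated aryl bromide and the benzyl ether being inert to hydroxide.

Step 4
Reactants: 5 [2-(benzyloxy)-5-bromo-3-methoxyphenyl]acetic acid; 6 (4S)-4-benzyl-1,3-oxazolidin-2-one
Product: 8 (4S)-4-benzyl-3-{[2-(benzyloxy)-5-bromo-3-methoxyphenyl]acetyl}-1,3-oxazolidin-2-one, via mixed pivalic anhydride 7 (not isolated)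
Conditions: PivCl, Et3N, THF, −20 °C; then 6, LiCl, −20 °C → rt
Reagents that add atoms: pivaloyl chloride, CC(C)(C)C(=O)Cl (its atoms stay in 7 only)
Why: N-acylation of the oxazolidinone through the mixed anhydride, the LiCl-activated auxiliary attacking the less hindered arylacetyl carbonyl.

Step 5
Reactants: 9 syringaldehyde (4-hydroxy-3,5-dimethoxybenzaldehyde)
Product: 10 4-(benzyloxy)-3,5-dimethoxybenzaldehyde
Conditions: BnBr, K2CO3, DMF, 60 °C
Reagents that add atoms: benzyl bromide, BrCc1ccccc1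
Why: Williamson ether synthesis should protect the ring C phenol, which would otherwise form a quinone methide from the benzylic bromide made in step 7.

Step 6
Reactants: 10 4-(benzyloxy)-3,5-dimethoxybenzaldehyde
Product: 11 [4-(benzyloxy)-3,5-dimethoxyphenyl]methanol
Conditions: NaBH4, MeOH, 0 °C
Reagents that add atoms: none
Why: borohydride reduction of the aldehyde to the benzylic alcohol.

Step 7
Reactants: 11 [4-(benzyloxy)-3,5-dimethoxyphenyl]methanol
Product: 12 2-(benzyloxy)-5-(bromomethyl)-1,3-dimethoxybenzene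
Conditions: PBr3, CH2Cl2, 0 °C
Reagents that add atoms: phosphorus tribromide, BrP(Br)Br
Why: conversion of the electron-rich benzylic alcohol into the bromide through its phosphite ester, used directly in step 8.

Step 8
Reactants: 8 (4S)-4-benzyl-3-{[2-(benzyloxy)-5-bromo-3-methoxyphenyl]acetyl}-1,3-oxazolidin-2-one; 12 2-(benzyloxy)-5-(bromomethyl)-1,3-dimethoxybenzene
Product: 13 (4S)-4-benzyl-3-{(2S)-2-[2-(benzyloxy)-5-bromo-3-methoxyphenyl]-3-[4-(benzyloxy)-3,5-dimethoxyphenyl]propanoyl}-1,3-oxazolidin-2-one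
Conditions: NaN(SiMe3)2, THF, −78 °C; then 12, −78 → −40 °C
Reagents that add atoms: none
Why: Evans asymmetric alkylation, in which the chelated sodium Z-enolate is attacked by the benzylic bromide on the face away from the C4 benzyl group of the (S)-auxiliary, which should set the (S) centre that becomes C3 of the dihydrofuran.

Step 9
Reactants: 13 the alkylated imide
Product: 14 (2S)-2-[2-(benzyloxy)-5-bromo-3-methoxyphenyl]-3-[4-(benzyloxy)-3,5-dimethoxyphenyl]propan-1-ol
Conditions: LiBH4, MeOH (1 equiv), THF, 0 °C → rt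
Reagents that add atoms: none
Why: reductive cleavage of the N-acyl oxazolidinone at the exocyclic carbonyl should free the primary alcohol without touching the α-aryl centre, and the auxiliary is recovered.

Step 10
Reactants: 14 the (2S)-diarylpropanol
Product: 15 (2S)-2-[2-(benzyloxy)-5-bromo-3-methoxyphenyl]-3-[4-(benzyloxy)-3,5-dimethoxyphenyl]propyl pivalate
Conditions: PivCl, pyridine, DMAP (cat.), CH2Cl2, 0 °C → rt
Reagents that add atoms: pivaloyl chloride, CC(C)(C)C(=O)Cl
Why: acylation of the primary alcohol gives an ester without α-hydrogens that should survive Lewis acid, oxidant, carbonate and boron enolate chemistry and fall to hydride in step 21.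

Step 11
Reactants: 15 the dibenzyl pivalate
Product: 16 (2S)-2-(5-bromo-2-hydroxy-3-methoxyphenyl)-3-(4-hydroxy-3,5-dimethoxyphenyl)propyl pivalate
Conditions: BCl3, pentamethylbenzene, CH2Cl2, −78 °C; MeOH quench
Reagents that add atoms: none
Why: Lewis acid cleavage of both aryl benzyl ethers with a cation scavenger, which at −78 °C should spare the methyl ethers, the pivalate and the aryl bromide that hydrogenolysis would remove.

Step 12
Reactants: 16 (2S)-2-(5-bromo-2-hydroxy-3-methoxyphenyl)-3-(4-hydroxy-3,5-dimethoxyphenyl)propyl pivalate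
Product: 18 [(2R,3S)-5-bromo-2-(4-hydroxy-3,5-dimethoxyphenyl)-7-methoxy-2,3-dihydro-1-benzofuran-3-yl]methyl pivalate, via para-quinone methide 17 (not isolated)
Conditions: Ag2O (1.1 equiv), CH2Cl2, rt, dark
Reagents that add atoms: none
Why: Ag2O removes two electrons and two protons from the 4-alkyl-2,6-dimethoxyphenol of ring C (phenoxyl radical, then loss of the benzylic hydrogen) to give para-quinone methide 17, and the ring D phenol adds to its exocyclic carbon, which restores the aromaticity of ring C and forms O1–C2. The closest known reaction type is the Ag2O oxidation of 4-alkylsyringols to quinone methides with oxa-conjugate addition of a phenol, as used to close 2-aryl-2,3-dihydrobenzofurans. The dihydrofuran ring closes in a 5-exo-trig mode. The new C2 centre is controlled by C3: the aryl group should end up trans to the CH2OPiv group, because the trans transition state avoids eclipsing of the two substituents and because the addition can revert through the quinone methide, so the more stable (2R,3S) isomer is expected. The step needs oxidation of ring C in preference to ring D, which the two methoxy donors of ring C and the bromine para to the ring D phenol secure (no para-quinone methide possible there, higher oxidation potential). The oxidant is held near one equivalent because 18 is still a syringyl phenol with a benzylic hydrogen.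

Step 13
Reactants: 19 (4R)-4-benzyl-1,3-oxazolidin-2-one
Product: 20 (4R)-4-benzyl-3-(bromoacetyl)-1,3-oxazolidin-2-one
Conditions: n-BuLi, THF, −78 °C; then BrCH2COBr
Reagents that add atoms: bromoacetyl bromide, BrCC(Br)=O
Why: N-acylation of the lithiated oxazolidinone by the acid bromide, which reacts at the acyl carbon far faster than at the CH2Br carbon.

Step 14
Reactants: 9 syringaldehyde; 20 (4R)-4-benzyl-3-(bromoacetyl)-1,3-oxazolidin-2-one
Product: 21 4-{2-[(4R)-4-benzyl-2-oxo-1,3-oxazolidin-3-yl]-2-oxoethoxy}-3,5-dimethoxybenzaldehyde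
Conditions: K2CO3, DMF, rt
Reagents that add atoms: none
Why: Williamson ether synthesis, the primary α-bromo imide being alkylated by the phenoxide faster than the imide carbonyl is attacked, to give a ring B piece with the aldehyde for the first aldol and the imide for the second.

Step 15
Reactants: 18 the dihydrobenzofuran phenol; 20 (4R)-4-benzyl-3-(bromoacetyl)-1,3-oxazolidin-2-one
Product: 22 [(2R,3S)-2-(4-{2-[(4R)-4-benzyl-2-oxo-1,3-oxazolidin-3-yl]-2-oxoethoxy}-3,5-dimethoxyphenyl)-5-bromo-7-methoxy-2,3-dihydro-1-benzofuran-3-yl]methyl pivalate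
Conditions: K2CO3, acetone, rt
Reagents that add atoms: none
Why: Williamson ether synthesis on the hindered 2,6-dimethoxyphenoxide with an unhindered α-bromo imide; any reversible opening of the phenoxide of 18 to the quinone methide recloses to the trans isomer, and alkylation ends that equilibrium.

Step 16
Reactants: 22 the ring C aryloxyacetyl imide; 21 the ring B aldehyde imide
Product: 23 syn-aldol adduct with C8' (R as the imide) and C7' (S), a (2R,3S)-3-aryl-2-aryloxy-3-hydroxypropanoyl imide (full name in the compound list)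
Conditions: Bu2BOTf (1.1 equiv), i-Pr2NEt, CH2Cl2, −78 → 0 °C; then 21, −78 → 0 °C; pH 7 buffer, MeOH, H2O2, 0 °C
Reagents that add atoms: none
Why: Evans boron aldol, in which the Z-dibutylboron enolate of the aryloxyacetyl imide adds to the aldehyde through a Zimmerman–Traxler chair on the enolate face left open by the (R)-auxiliary, which should give the 2,3-syn adduct with C8' in its final configuration; the imide of 21 is not enolised because the enolate is formed before 21 is added.

Step 17
Reactants: 23 the syn-aldol adduct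
Product: 24 4-nitrobenzoate of the C7'-inverted alcohol, (2R,3R) in the propanoyl chain
Conditions: PPh3, DIAD, 4-nitrobenzoic acid, toluene, 0 °C → rt
Reagents that add atoms: 4-nitrobenzoic acid, OC(=O)c1ccc(cc1)[N+](=O)[O-]
Why: Mitsunobu esterification, in which 4-nitrobenzoate displaces the alkoxyphosphonium ion of the benzylic carbinol with inversion, turning the threo (syn) unit into the erythro (anti) unit with C7' (R); the α-hydrogen of the imide lies in the imide plane through allylic strain, which should hold back elimination.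

Step 18
Reactants: 25 vanillin (4-hydroxy-3-methoxybenzaldehyde)
Product: 26 3-methoxy-4-[(triisopropylsilyl)oxy]benzaldehyde
Conditions: TIPSCl, imidazole, DMF, rt
Reagents that add atoms: triisopropylsilyl chloride, CC(C)[Si](Cl)(C(C)C)C(C)C
Why: silylation of the phenol gives a ring A protecting group that is stable to boron enolates, Mitsunobu conditions, LiBH4 and aqueous carbonate and leaves with fluoride at the end.

Step 19
Reactants: 24 the ring B oxyacetyl imide 4-nitrobenzoate; 26 3-methoxy-4-[(triisopropylsilyl)oxy]benzaldehyde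
Product: 27 second syn-aldol adduct with C8 (R as the imide) and C7 (S)
Conditions: Bu2BOTf (1.1 equiv), i-Pr2NEt, CH2Cl2, −78 → 0 °C; then 26, −78 → 0 °C; pH 7 buffer, MeOH, H2O2, 0 °C
Reagents that add atoms: none
Why: Evans boron aldol as in step 16, in which only the unbranched oxyacetyl imide on ring B should be enolised (the α-branched imide is kinetically non-acidic through allylic strain) and its (R)-auxiliary again directs the syn adduct with C8 in its final configuration.

Step 20
Reactants: 27 the second syn-aldol adduct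
Product: 28 bis(4-nitrobenzoate) with C7 inverted to (R)
Conditions: PPh3, DIAD, 4-nitrobenzoic acid, toluene, 0 °C → rt
Reagents that add atoms: 4-nitrobenzoic acid, OC(=O)c1ccc(cc1)[N+](=O)[O-]
Why: Mitsunobu esterification with inversion at the benzylic carbinol C7, which should complete the second erythro unit.

Step 21
Reactants: 28 the bis(4-nitrobenzoate) bis(imide)
Product: 29 (1R,2S)-2-{4-[(1R,2S)-2-{4-[(2R,3S)-5-bromo-3-(hydroxymethyl)-7-methoxy-2,3-dihydro-1-benzofuran-2-yl]-2,6-dimethoxyphenoxy}-1,3-dihydroxypropyl]-2,6-dimethoxyphenoxy}-1-{3-methoxy-4-[(triisopropylsilyl)oxy]phenyl}propane-1,3-diol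
Conditions: LiBH4 (excess), MeOH, THF, 0 → 40 °C
Reagents that add atoms: none
Why: hydride reduction, in which LiBH4 reduces both N-acyl oxazolidinones to the primary alcohols C9 and C9' and cleaves the two 4-nitrobenzoates and the pivalate without touching a stereocentre; the ring A phenol stays silylated, so no phenoxide para to a benzylic ester can form and fragment to a quinone methide.

Step 22
Reactants: 29 the silylated bromo pentaol
Product: 31 O-triisopropylsilyl ether of the target at the ring A phenol, via diethyl acetal 30 (not isolated)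
Conditions: (E)-(EtO)2CHCH=CH–Bpin, Pd(dppf)Cl2, K2CO3, dioxane/H2O, 70 °C; then 0.5 M HCl, THF, 0 °C → rt
Reagents that add atoms: (E)-2-(3,3-diethoxyprop-1-en-1-yl)-4,4,5,5-tetramethyl-1,3,2-dioxaborolane, CCOC(OCC)/C=C/B1OC(C)(C)C(C)(C)O1; water, O
Why: Suzuki–Miyaura coupling of the aryl bromide with the (E)-alkenylboronate with retention of alkene geometry, then mild acid hydrolysis of the allylic acetal to the (E)-enal, both of which the free alcohols and the silyl ether should tolerate.

Step 23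
Reactants: 31 the silylated enal
Product: 32 CNP0192639.1, (2E)-3-[(2R,3S)-2-(4-{[(1R,2S)-1-(4-{[(1R,2S)-1,3-dihydroxy-1-(4-hydroxy-3-methoxyphenyl)propan-2-yl]oxy}-3,5-dimethoxyphenyl)-1,3-dihydroxypropan-2-yl]oxy}-3,5-dimethoxyphenyl)-3-(hydroxymethyl)-7-methoxy-2,3-dihydro-1-benzofuran-5-yl]prop-2-enal
Conditions: TBAF, AcOH, THF, 0 °C
Reagents that add atoms: none
Why: fluoride cleavage of the aryl silyl ether, buffered with acetic acid so that the enal and the para-hydroxybenzylic alcohol are not exposed to free phenoxide or base.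

## Compound list

1 | 5-bromo-2-hydroxy-3-methoxybenzaldehyde | COc1cc(Br)cc(C=O)c1O | starting material
2 | 2-(benzyloxy)-5-bromo-3-methoxybenzaldehyde | COc1cc(Br)cc(C=O)c1OCc1ccccc1 | intermediate
3 | N-{2-[2-(benzyloxy)-5-bromo-3-methoxyphenyl]-1-tosylethenyl}formamide | COc1cc(Br)cc(C=C(NC=O)S(=O)(=O)c2ccc(C)cc2)c1OCc1ccccc1 | intermediate
4 | [2-(benzyloxy)-5-bromo-3-methoxyphenyl]acetonitrile | COc1cc(Br)cc(CC#N)c1OCc1ccccc1 | intermediate
5 | [2-(benzyloxy)-5-bromo-3-methoxyphenyl]acetic acid | COc1cc(Br)cc(CC(=O)O)c1OCc1ccccc1 | intermediate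
6 | (4S)-4-benzyl-1,3-oxazolidin-2-one | O=C1N[C@@H](Cc2ccccc2)CO1 | starting material
7 | [2-(benzyloxy)-5-bromo-3-methoxyphenyl]acetic pivalic anhydride | COc1cc(Br)cc(CC(=O)OC(=O)C(C)(C)C)c1OCc1ccccc1 | intermediate
8 | (4S)-4-benzyl-3-{[2-(benzyloxy)-5-bromo-3-methoxyphenyl]acetyl}-1,3-oxazolidin-2-one | COc1cc(Br)cc(CC(=O)N2[C@@H](Cc3ccccc3)COC2=O)c1OCc1ccccc1 | intermediate
9 | syringaldehyde (4-hydroxy-3,5-dimethoxybenzaldehyde) | COc1cc(C=O)cc(OC)c1O | starting material
10 | 4-(benzyloxy)-3,5-dimethoxybenzaldehyde | COc1cc(C=O)cc(OC)c1OCc1ccccc1 | intermediate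
11 | [4-(benzyloxy)-3,5-dimethoxyphenyl]methanol | COc1cc(CO)cc(OC)c1OCc1ccccc1 | intermediate
12 | 2-(benzyloxy)-5-(bromomethyl)-1,3-dimethoxybenzene | COc1cc(CBr)cc(OC)c1OCc1ccccc1 | intermediate
13 | (4S)-4-benzyl-3-{(2S)-2-[2-(benzyloxy)-5-bromo-3-methoxyphenyl]-3-[4-(benzyloxy)-3,5-dimethoxyphenyl]propanoyl}-1,3-oxazolidin-2-one | COc1cc(Br)cc([C@H](Cc2cc(OC)c(OCc3ccccc3)c(OC)c2)C(=O)N2[C@@H](Cc3ccccc3)COC2=O)c1OCc1ccccc1 | intermediate
14 | (2S)-2-[2-(benzyloxy)-5-bromo-3-methoxyphenyl]-3-[4-(benzyloxy)-3,5-dimethoxyphenyl]propan-1-ol | COc1cc(Br)cc([C@H](Cc2cc(OC)c(OCc3ccccc3)c(OC)c2)CO)c1OCc1ccccc1 | intermediate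
15 | (2S)-2-[2-(benzyloxy)-5-bromo-3-methoxyphenyl]-3-[4-(benzyloxy)-3,5-dimethoxyphenyl]propyl pivalate | COc1cc(Br)cc([C@H](Cc2cc(OC)c(OCc3ccccc3)c(OC)c2)COC(=O)C(C)(C)C)c1OCc1ccccc1 | intermediate
16 | (2S)-2-(5-bromo-2-hydroxy-3-methoxyphenyl)-3-(4-hydroxy-3,5-dimethoxyphenyl)propyl pivalate | COc1cc(Br)cc([C@H](Cc2cc(OC)c(O)c(OC)c2)COC(=O)C(C)(C)C)c1O | intermediate
17 | (2S)-2-(5-bromo-2-hydroxy-3-methoxyphenyl)-3-(3,5-dimethoxy-4-oxocyclohexa-2,5-dien-1-ylidene)propyl pivalate | COC1=CC(=C[C@@H](c2cc(Br)cc(OC)c2O)COC(=O)C(C)(C)C)C=C(OC)C1=O | intermediate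
18 | [(2R,3S)-5-bromo-2-(4-hydroxy-3,5-dimethoxyphenyl)-7-methoxy-2,3-dihydro-1-benzofuran-3-yl]methyl pivalate | COc1cc(cc(OC)c1O)[C@@H]2Oc3c(OC)cc(Br)cc3[C@H]2COC(=O)C(C)(C)C | intermediate
19 | (4R)-4-benzyl-1,3-oxazolidin-2-one | O=C1N[C@H](Cc2ccccc2)CO1 | starting material
20 | (4R)-4-benzyl-3-(bromoacetyl)-1,3-oxazolidin-2-one | O=C(CBr)N1[C@H](Cc2ccccc2)COC1=O | intermediate
21 | 4-{2-[(4R)-4-benzyl-2-oxo-1,3-oxazolidin-3-yl]-2-oxoethoxy}-3,5-dimethoxybenzaldehyde | COc1cc(C=O)cc(OC)c1OCC(=O)N1[C@H](Cc2ccccc2)COC1=O | intermediate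
22 | [(2R,3S)-2-(4-{2-[(4R)-4-benzyl-2-oxo-1,3-oxazolidin-3-yl]-2-oxoethoxy}-3,5-dimethoxyphenyl)-5-bromo-7-methoxy-2,3-dihydro-1-benzofuran-3-yl]methyl pivalate | COc1cc(cc(OC)c1OCC(=O)N1[C@H](Cc2ccccc2)COC1=O)[C@@H]2Oc3c(OC)cc(Br)cc3[C@H]2COC(=O)C(C)(C)C | intermediate
23 | (4R)-4-benzyl-3-[(2R,3S)-3-(4-{2-[(4R)-4-benzyl-2-oxo-1,3-oxazolidin-3-yl]-2-oxoethoxy}-3,5-dimethoxyphenyl)-2-(4-{(2R,3S)-5-bromo-7-methoxy-3-[(pivaloyloxy)methyl]-2,3-dihydro-1-benzofuran-2-yl}-2,6-dimethoxyphenoxy)-3-hydroxypropanoyl]-1,3-oxazolidin-2-one | COc1cc([C@H](O)[C@H](C(=O)N2[C@H](Cc3ccccc3)COC2=O)Oc2c(OC)cc([C@@H]3Oc4c(OC)cc(Br)cc4[C@H]3COC(=O)C(C)(C)C)cc2OC)cc(OC)c1OCC(=O)N1[C@H](Cc2ccccc2)COC1=O | intermediate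
24 | (1R,2R)-1-(4-{2-[(4R)-4-benzyl-2-oxo-1,3-oxazolidin-3-yl]-2-oxoethoxy}-3,5-dimethoxyphenyl)-3-[(4R)-4-benzyl-2-oxo-1,3-oxazolidin-3-yl]-2-(4-{(2R,3S)-5-bromo-7-methoxy-3-[(pivaloyloxy)methyl]-2,3-dihydro-1-benzofuran-2-yl}-2,6-dimethoxyphenoxy)-3-oxopropyl 4-nitrobenzoate | COc1cc([C@@H](OC(=O)c2ccc(cc2)[N+](=O)[O-])[C@H](C(=O)N2[C@H](Cc3ccccc3)COC2=O)Oc2c(OC)cc([C@@H]3Oc4c(OC)cc(Br)cc4[C@H]3COC(=O)C(C)(C)C)cc2OC)cc(OC)c1OCC(=O)N1[C@H](Cc2ccccc2)COC1=O | intermediate
25 | vanillin (4-hydroxy-3-methoxybenzaldehyde) | COc1cc(C=O)ccc1O | starting material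
26 | 3-methoxy-4-[(triisopropylsilyl)oxy]benzaldehyde | COc1cc(C=O)ccc1O[Si](C(C)C)(C(C)C)C(C)C | intermediate
27 | second syn-aldol adduct: compound 24 in which the OCH2C(=O) carbon on ring B has become C8 (R), bearing the carbinol C7 (S), CH(OH)[3-methoxy-4-(triisopropylsilyloxy)phenyl]; a (2R,3S)-3-aryl-2-aryloxy-3-hydroxypropanoyl imide of (4R)-4-benzyl-1,3-oxazolidin-2-one | COc1cc([C@H](O)[C@H](C(=O)N2[C@H](Cc3ccccc3)COC2=O)Oc2c(OC)cc([C@@H](OC(=O)c3ccc(cc3)[N+](=O)[O-])[C@H](C(=O)N3[C@H](Cc4ccccc4)COC3=O)Oc3c(OC)cc([C@@H]4Oc5c(OC)cc(Br)cc5[C@H]4COC(=O)C(C)(C)C)cc3OC)cc2OC)ccc1O[Si](C(C)C)(C(C)C)C(C)C | intermediate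
28 | bis(4-nitrobenzoate): compound 27 with C7 inverted to (R) and esterified as its 4-nitrobenzoate, (2R,3R) in both propanoyl chains | COc1cc([C@@H](OC(=O)c2ccc(cc2)[N+](=O)[O-])[C@H](C(=O)N2[C@H](Cc3ccccc3)COC2=O)Oc2c(OC)cc([C@@H](OC(=O)c3ccc(cc3)[N+](=O)[O-])[C@H](C(=O)N3[C@H](Cc4ccccc4)COC3=O)Oc3c(OC)cc([C@@H]4Oc5c(OC)cc(Br)cc5[C@H]4COC(=O)C(C)(C)C)cc3OC)cc2OC)ccc1O[Si](C(C)C)(C(C)C)C(C)C | intermediate
29 | (1R,2S)-2-{4-[(1R,2S)-2-{4-[(2R,3S)-5-bromo-3-(hydroxymethyl)-7-methoxy-2,3-dihydro-1-benzofuran-2-yl]-2,6-dimethoxyphenoxy}-1,3-dihydroxypropyl]-2,6-dimethoxyphenoxy}-1-{3-methoxy-4-[(triisopropylsilyl)oxy]phenyl}propane-1,3-diol | COc1cc([C@@H](O)[C@H](CO)Oc2c(OC)cc([C@@H](O)[C@H](CO)Oc3c(OC)cc([C@@H]4Oc5c(OC)cc(Br)cc5[C@H]4CO)cc3OC)cc2OC)ccc1O[Si](C(C)C)(C(C)C)C(C)C | intermediate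
30 | compound 29 with the 5-bromo group replaced by (1E)-3,3-diethoxyprop-1-en-1-yl | COc1cc([C@@H](O)[C@H](CO)Oc2c(OC)cc([C@@H](O)[C@H](CO)Oc3c(OC)cc([C@@H]4Oc5c(OC)cc(/C=C/C(OCC)OCC)cc5[C@H]4CO)cc3OC)cc2OC)ccc1O[Si](C(C)C)(C(C)C)C(C)C | intermediate
31 | ring A O-triisopropylsilyl ether of the target, (2E)-3-{dihydrobenzofuran-5-yl}prop-2-enal with (2R,3S), (7R,8S) and (7'R,8'S) centres | COc1cc([C@@H](O)[C@H](CO)Oc2c(OC)cc([C@@H](O)[C@H](CO)Oc3c(OC)cc([C@@H]4Oc5c(OC)cc(/C=C/C=O)cc5[C@H]4CO)cc3OC)cc2OC)ccc1O[Si](C(C)C)(C(C)C)C(C)C | intermediate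
32 | CNP0192639.1, (2E)-3-[(2R,3S)-2-(4-{[(1R,2S)-1-(4-{[(1R,2S)-1,3-dihydroxy-1-(4-hydroxy-3-methoxyphenyl)propan-2-yl]oxy}-3,5-dimethoxyphenyl)-1,3-dihydroxypropan-2-yl]oxy}-3,5-dimethoxyphenyl)-3-(hydroxymethyl)-7-methoxy-2,3-dihydro-1-benzofuran-5-yl]prop-2-enal | COc1cc([C@@H](O)[C@H](CO)Oc2c(OC)cc([C@@H](O)[C@H](CO)Oc3c(OC)cc([C@@H]4Oc5c(OC)cc(/C=C/C=O)cc5[C@H]4CO)cc3OC)cc2OC)ccc1O | target

## Step count and risks

Total step count: 23.
Longest linear sequence: 17 steps (steps 1–4, 8–12, 15–17 and 19–23, from 1).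

Steps most likely to fail:

1. Step 12 (oxidative ring closure). The quinone methide may be lost before it closes, by tautomerisation to the stilbene through the doubly activated C3 hydrogen or by intermolecular coupling. The product, still a syringyl phenol with a benzylic hydrogen, may also be oxidised further towards the benzofuran. Fallback: oxidation and ring closure would be separated. From 16, DDQ (1 equiv) in CH2Cl2/MeOH at 0 °C should trap the quinone methide at once as the benzylic methyl ether (2S)-2-(5-bromo-2-hydroxy-3-methoxyphenyl)-3-(4-hydroxy-3,5-dimethoxyphenyl)-3-methoxypropyl pivalate F1 (both epimers at the new centre serve). Catalytic TsOH in CH2Cl2 would then ionise the benzylic ether to the para-hydroxybenzyl cation, which the ring D phenol captures under equilibrating, non-oxidising conditions to give the trans isomer, coming back to the route at 18.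

2. Step 17 (first Mitsunobu inversion; step 20 shares the risk). The alkoxyphosphonium ion may eliminate towards the α-aryloxy cinnamoyl imide, or ionise at the benzylic carbon so that inversion is incomplete. Fallback: inversion by oxidation and catalyst-controlled reduction in place of displacement. From 23, Dess–Martin periodinane with NaHCO3 in CH2Cl2 should give the β-keto imide F2, whose C8' centre is held by allylic strain. Noyori transfer hydrogenation with RuCl[(S,S)-TsDPEN](p-cymene) in HCO2H/Et3N should deliver hydride to the aryl ketone under catalyst control to give the (7'R) anti-aldol alcohol F3. Acylation with 4-nitrobenzoyl chloride and pyridine then returns to the route at 24.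

3. Step 19 (second aldol in the presence of the first unit). Bu2BOTf and the amine may enolise the wrong imide and expel the neighbouring 4-nitrobenzoate by an E1cB process, or the enolisation of the ring B imide may stall. Fallback: the order of aldol and inversion would be exchanged so that no β-acyloxy imide meets the enolisation conditions. From 23, Bu2BOTf (2.3 equiv) and i-Pr2NEt would hold the free C7' hydroxyl as its dibutylboron aldolate, the usual resting state of a boron aldol, and enolise the ring B imide. Addition of 26 should then give the bis-aldol diol F4. One double Mitsunobu reaction (PPh3, DIAD, 4-nitrobenzoic acid) would invert C7 and C7' together and return to the route at 28, skipping 24 and 27.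

## Further compounds

F1 | step 12 | (2S)-2-(5-bromo-2-hydroxy-3-methoxyphenyl)-3-(4-hydroxy-3,5-dimethoxyphenyl)-3-methoxypropyl pivalate (both C3 epimers) | COc1cc(Br)cc([C@H](C(OC)c2cc(OC)c(O)c(OC)c2)COC(=O)C(C)(C)C)c1O
F2 | step 17 | β-keto imide: compound 23 with the C7' carbinol oxidised to the ketone, (2R)-2-aryloxy-3-aryl-3-oxopropanoyl imide | COc1cc(C(=O)[C@H](C(=O)N2[C@H](Cc3ccccc3)COC2=O)Oc2c(OC)cc([C@@H]3Oc4c(OC)cc(Br)cc4[C@H]3COC(=O)C(C)(C)C)cc2OC)cc(OC)c1OCC(=O)N1[C@H](Cc2ccccc2)COC1=O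
F3 | step 17 | anti-aldol alcohol: the C7' epimer of 23, (2R,3R)-3-aryl-2-aryloxy-3-hydroxypropanoyl imide | COc1cc([C@@H](O)[C@H](C(=O)N2[C@H](Cc3ccccc3)COC2=O)Oc2c(OC)cc([C@@H]3Oc4c(OC)cc(Br)cc4[C@H]3COC(=O)C(C)(C)C)cc2OC)cc(OC)c1OCC(=O)N1[C@H](Cc2ccccc2)COC1=O
F4 | step 19 | bis-aldol diol: compound 27 with a free (S)-hydroxyl at C7' in place of the 4-nitrobenzoate, both units syn (2R,3S) | COc1cc([C@H](O)[C@H](C(=O)N2[C@H](Cc3ccccc3)COC2=O)Oc2c(OC)cc([C@H](O)[C@H](C(=O)N3[C@H](Cc4ccccc4)COC3=O)Oc3c(OC)cc([C@@H]4Oc5c(OC)cc(Br)cc5[C@H]4COC(=O)C(C)(C)C)cc3OC)cc2OC)ccc1O[Si](C(C)C)(C(C)C)C(C)C
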